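Everything rests on cutting ring A, the indole that carries the aldehyde, at N1–C7a and C3–C3a. Its benzo ring is unsubstituted and the adjacent carbons C7a and C3a hold N1 and C3, so this ring can arrive as benzyne. One aryne formal [3+2] annulation then joins benzyne to the N–C2=C3 unit of a dehydroamino ester: the carbamate nitrogen is arylated and the aryl anion closes onto the beta carbon, giving the indoline-2-carboxylate form of ring A. The precursor is acyclic, a Z methyl 2-(Boc-amino)but-2-enoate whose C4 already bears both N-Boc indol-3-yl groups. Boc removal, ester reduction and a double MnO2 oxidation complete trisindolal.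

Key step: step 5

Remark: indoline 11 is racemic and its relative configuration at C2/C3 is not critical; the trans isomer is drawn throughout, and both centres are lost in step 8.

Step 1
Reactants: 1 indole (2.05 equiv); 2 2,2-dimethoxyacetaldehyde (60 wt% aqueous solution)
Product: 4 3,3'-(2,2-dimethoxyethane-1,1-diyl)bis(1H-indole), via indolyl carbinol 3 (not isolated)
Conditions: TsOH·H2O (5 mol%), MeOH, 0 °C → rt
Reagents that add atoms: none
Why: Acid-catalysed double Friedel–Crafts reaction (bis(indolyl)methane synthesis) at the nucleophilic C3 of indole runs through carbinol 3 and its azafulvenium ion, while methanol as solvent keeps the pendant dimethyl acetal from ionising productively.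

Step 2
Reactants: 4 3,3'-(2,2-dimethoxyethane-1,1-diyl)bis(1H-indole)
Product: 5 di-tert-butyl 3,3'-(2,2-dimethoxyethane-1,1-diyl)bis(1H-indole-1-carboxylate)
Conditions: Boc2O (2.5 equiv), 4-(dimethylamino)pyridine (DMAP, 0.1 equiv), MeCN, rt
Reagents that add atoms: di-tert-butyl dicarbonate (Boc2O), CC(C)(C)OC(=O)OC(=O)OC(C)(C)C
Why: Nucleophilic catalysis by DMAP transfers Boc to both indole nitrogens (carbamate protection), which blocks their later arylation by benzyne and makes the rings electron-poor enough to survive the acid of step 3 without 1,2-shift.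

Step 3
Reactants: 5 di-tert-butyl 3,3'-(2,2-dimethoxyethane-1,1-diyl)bis(1H-indole-1-carboxylate)
Product: 6 2,2-bis(1-Boc-indol-3-yl)acetaldehyde
Conditions: 1 M aq. HCl/THF (1:3), 40 °C, argon; crude product used at once
Reagents that add atoms: water, O
Why: Acid-catalysed acetal hydrolysis in dilute aqueous acid should leave the indole N-Boc groups in place, and the enolisable, air-sensitive α,α-diaryl acetaldehyde is carried on crude.

Step 4
Reactants: 6 2,2-bis(1-Boc-indol-3-yl)acetaldehyde; 7 Boc-α-phosphonoglycine trimethyl ester (1.2 equiv)
Product: 8 methyl (Z)-2-(Boc-amino)-4,4-bis(1-Boc-indol-3-yl)but-2-enoate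
Conditions: 7, 1,1,3,3-tetramethylguanidine (TMG, 1.15 equiv), THF, −78 °C; then 6, −78 → 0 °C
Reagents that add atoms: none
Why: Horner–Wadsworth–Emmons olefination with the preformed, weakly basic anion of the phosphonoglycinate adds to the aldehyde at low temperature in preference to enolising it and is known to give the Z dehydroamino ester, in which NHBoc and the C4 substituent are cis.

Step 5
Reactants: 8 methyl (Z)-2-(Boc-amino)-4,4-bis(1-Boc-indol-3-yl)but-2-enoate; 9 2-(trimethylsilyl)phenyl trifluoromethanesulfonate (2.0 equiv, slow addition)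
Product: 11 methyl (2R*,3R*)-1-Boc-3-[bis(1-Boc-indol-3-yl)methyl]indoline-2-carboxylate (trans, racemic), via benzyne 10 (not isolated)
Conditions: tetrabutylammonium difluorotriphenylsilicate (TBAT, 2.5 equiv), THF, rt, argon
Reagents that add atoms: none
Why: Fluoride from TBAT attacks the silicon of 9 and expels triflate to give benzyne 10; the carbamate nitrogen of 8, deprotonated by fluoride or by the enolate of a previous turnover, adds to it (N1–C7a), the ortho aryl anion adds to the β-carbon of the acrylate (C3–C3a), and the ester enolate is protonated at C2. The closest known reaction is the fluoride-triggered formal [3+2] annulation of arynes with N-Boc dehydroalanine esters to indoline-2-carboxylates, applied here to an acceptor that carries a β-substituent. The only ring formed, the five-membered ring of ring A, closes by 5-endo-trig conjugate addition of the aryl anion, which the new N-aryl bond holds next to the alkene. C3 is created in this closure with no controlling element and C2 by protonation of the enolate under the influence of the bulky C3 group, so a racemic indoline should result, drawn as the trans isomer favoured on equilibration; the ratio is immaterial because both centres become sp2 in step 8. No regiochemical question arises since benzyne is symmetric; what the step needs is that ring closure outruns protonation of the aryl anion and base-induced migration of the alkene toward the bis(indolyl)methine, which is served by THF as a non-acidic solvent in place of acetonitrile, by the mild anhydrous fluoride source and by slow addition of 9. The indole N-Boc groups prevent N-arylation of the indoles, and the tert-butyl carbamate resists acyl transfer to the aryl anion.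

Step 6
Reactants: 11 methyl (2R*,3R*)-1-Boc-3-[bis(1-Boc-indol-3-yl)methyl]indoline-2-carboxylate
Product: 12 methyl (2R*,3R*)-3-[bis(1H-indol-3-yl)methyl]indoline-2-carboxylate (trans, racemic)
Conditions: trifluoroacetic acid/CH2Cl2 (1:2), 0 °C → rt, argon; then aq. NaHCO3
Reagents that add atoms: none
Why: Acidolysis of the three tert-butyl carbamates (Boc removal) leaves the methyl ester alone, and the indoles stay deactivated as N-carboxylic acids until work-up, which protects the bis(indolyl)methane from acid cleavage and tert-butylation.

Step 7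
Reactants: 12 methyl (2R*,3R*)-3-[bis(1H-indol-3-yl)methyl]indoline-2-carboxylate
Product: 13 {(2R*,3R*)-3-[bis(1H-indol-3-yl)methyl]indolin-2-yl}methanol (trans, racemic)
Conditions: LiAlH4 (5 equiv), THF, 0 °C → rt; H2O/aq. NaOH work-up
Reagents that add atoms: none
Why: Hydride reduction of the α-amino ester with LiAlH4 gives the primary alcohol, the excess reagent covering the three acidic N–H groups, and nothing else in the molecule is reducible.

Step 8
Reactants: 13 {(2R*,3R*)-3-[bis(1H-indol-3-yl)methyl]indolin-2-yl}methanol
Product: 15 trisindolal, via indol-2-ylmethanol 14 (not isolated)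
Conditions: activated MnO2 (ca. 20 equiv), CH2Cl2, rt → reflux
Reagents that add atoms: none
Why: Activated MnO2 first dehydrogenates the indoline to the aromatic indole, which erases both stereocentres, and then oxidises the indol-2-ylmethanol so formed, an activated benzylic-type alcohol, to the aldehyde without going on to the acid.

Compound list
1 | indole (1H-indole) | c1ccc2[nH]ccc2c1 | starting material
2 | 2,2-dimethoxyacetaldehyde | COC(OC)C=O | starting material
3 | 1-(1H-indol-3-yl)-2,2-dimethoxyethan-1-ol (racemic, not isolated) | COC(OC)C(O)c1c[nH]c2ccccc12 | intermediate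
4 | 3,3'-(2,2-dimethoxyethane-1,1-diyl)bis(1H-indole) | COC(OC)C(c1c[nH]c2ccccc12)c1c[nH]c2ccccc12 | intermediate
5 | di-tert-butyl 3,3'-(2,2-dimethoxyethane-1,1-diyl)bis(1H-indole-1-carboxylate) | COC(OC)C(c1cn(C(=O)OC(C)(C)C)c2ccccc12)c1cn(C(=O)OC(C)(C)C)c2ccccc12 | intermediate
6 | 2,2-bis(1-Boc-indol-3-yl)acetaldehyde | O=CC(c1cn(C(=O)OC(C)(C)C)c2ccccc12)c1cn(C(=O)OC(C)(C)C)c2ccccc12 | intermediate
7 | Boc-α-phosphonoglycine trimethyl ester, methyl 2-[(tert-butoxycarbonyl)amino]-2-(dimethoxyphosphoryl)acetate (racemic) | COC(=O)C(NC(=O)OC(C)(C)C)P(=O)(OC)OC | starting material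
8 | methyl (Z)-2-(Boc-amino)-4,4-bis(1-Boc-indol-3-yl)but-2-enoate | COC(=O)/C(NC(=O)OC(C)(C)C)=C/C(c1cn(C(=O)OC(C)(C)C)c2ccccc12)c1cn(C(=O)OC(C)(C)C)c2ccccc12 | intermediate
9 | 2-(trimethylsilyl)phenyl trifluoromethanesulfonate | C[Si](C)(C)c1ccccc1OS(=O)(=O)C(F)(F)F | starting material
10 | benzyne (not isolated) | C1=CC=CC#C1 | intermediate
11 | methyl (2R*,3R*)-1-Boc-3-[bis(1-Boc-indol-3-yl)methyl]indoline-2-carboxylate (trans, racemic; one enantiomer drawn) | COC(=O)[C@@H]1N(C(=O)OC(C)(C)C)c2ccccc2[C@H]1C(c1cn(C(=O)OC(C)(C)C)c2ccccc12)c1cn(C(=O)OC(C)(C)C)c2ccccc12 | intermediate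
12 | methyl (2R*,3R*)-3-[bis(1H-indol-3-yl)methyl]indoline-2-carboxylate (trans, racemic; one enantiomer drawn) | COC(=O)[C@@H]1Nc2ccccc2[C@H]1C(c1c[nH]c2ccccc12)c1c[nH]c2ccccc12 | intermediate
13 | {(2R*,3R*)-3-[bis(1H-indol-3-yl)methyl]indolin-2-yl}methanol (trans, racemic; one enantiomer drawn) | OC[C@@H]1Nc2ccccc2[C@H]1C(c1c[nH]c2ccccc12)c1c[nH]c2ccccc12 | intermediate
14 | {3-[bis(1H-indol-3-yl)methyl]-1H-indol-2-yl}methanol (not isolated) | OCc1[nH]c2ccccc2c1C(c1c[nH]c2ccccc12)c1c[nH]c2ccccc12 | intermediate
15 | trisindolal, 3-[bis(1H-indol-3-yl)methyl]-1H-indole-2-carbaldehyde (achiral) | O=Cc1[nH]c2ccccc2c1C(c1c[nH]c2ccccc12)c1c[nH]c2ccccc12 | target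

Total step count: 8. Longest linear sequence: 8 steps (1 and 2 to 15).

Steps most likely to fail

1. Step 5 (key step). The aryl anion may be protonated before it closes the ring, the alkene may migrate toward the bis(indolyl)methine in the basic medium, or benzyne may engage the allylic C–H in an ene reaction. Each of these processes consumes precursor 8 without forming ring A. Fallback: ring A is bought intact instead of being built from benzyne. It sets out from indole 1. Acid-catalysed condensation (TsOH·H2O, MeOH, rt to reflux) of two equivalents of 1 with commercial ethyl 3-formyl-1H-indole-2-carboxylate F1, a double Friedel–Crafts reaction of the tris(indolyl)methane type, should give ethyl 3-[bis(1H-indol-3-yl)methyl]-1H-indole-2-carboxylate F2. LiAlH4 in THF then reduces F2 to indol-2-ylmethanol 14, where the fallback comes back to the route, and MnO2 as in step 8 converts 14 into 15.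

2. Step 4. The base may enolise the α,α-diaryl aldehyde 6 faster than the phosphonate anion adds to it, and the product may suffer base-mediated migration of the double bond into conjugation with the indoles. Fallback: the olefination is done before the indoles are attached, so that no enolisable diaryl aldehyde is needed. It sets out from 2 and 7. The same Horner–Wadsworth–Emmons reaction (TMG, THF) on 2 should give methyl (Z)-2-[(tert-butoxycarbonyl)amino]-4,4-dimethoxybut-2-enoate F3. Sc(OTf)3-catalysed double Friedel–Crafts reaction of acetal F3 with indole 1 (2 equiv, MeCN) should give methyl (Z)-2-[(tert-butoxycarbonyl)amino]-4,4-bis(1H-indol-3-yl)but-2-enoate F4. Exhaustive acylation with Boc2O and DMAP then gives methyl (Z)-2-[bis(tert-butoxycarbonyl)amino]-4,4-bis(1-Boc-indol-3-yl)but-2-enoate F5. Mg(ClO4)2 in MeCN at 50 °C removes one Boc group selectively from the doubly acylated nitrogen and returns to 8.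

3. Step 8. Dehydrogenation of the hindered indoline may lag, and long exposure to a large excess of oxidant may degrade the amino alcohol or the bis(indolyl)methine before both oxidations are complete. Fallback: the two oxidations are separated and the first is run at the ester stage. It sets out from 12. Dehydrogenation over Pd/C in refluxing xylene should give methyl 3-[bis(1H-indol-3-yl)methyl]-1H-indole-2-carboxylate F6. LiAlH4 in THF reduces F6 to 14, where the route is rejoined, and a brief MnO2 treatment, which then has only the activated alcohol to oxidise, gives 15.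

Further compounds
F1 | step 5 | ethyl 3-formyl-1H-indole-2-carboxylate | CCOC(=O)c1[nH]c2ccccc2c1C=O
F2 | step 5 | ethyl 3-[bis(1H-indol-3-yl)methyl]-1H-indole-2-carboxylate | CCOC(=O)c1[nH]c2ccccc2c1C(c1c[nH]c2ccccc12)c1c[nH]c2ccccc12
F3 | step 4 | methyl (Z)-2-[(tert-butoxycarbonyl)amino]-4,4-dimethoxybut-2-enoate | COC(=O)/C(NC(=O)OC(C)(C)C)=C/C(OC)OC
F4 | step 4 | methyl (Z)-2-[(tert-butoxycarbonyl)amino]-4,4-bis(1H-indol-3-yl)but-2-enoate | COC(=O)/C(NC(=O)OC(C)(C)C)=C/C(c1c[nH]c2ccccc12)c1c[nH]c2ccccc12
F5 | step 4 | methyl (Z)-2-[bis(tert-butoxycarbonyl)amino]-4,4-bis(1-Boc-indol-3-yl)but-2-enoate | COC(=O)/C(N(C(=O)OC(C)(C)C)C(=O)OC(C)(C)C)=C/C(c1cn(C(=O)OC(C)(C)C)c2ccccc12)c1cn(C(=O)OC(C)(C)C)c2ccccc12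
F6 | step 8 | methyl 3-[bis(1H-indol-3-yl)methyl]-1H-indole-2-carboxylate | COC(=O)c1[nH]c2ccccc2c1C(c1c[nH]c2ccccc12)c1c[nH]c2ccccc12
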